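## Retrosynthetic overview

1. Target ⇐ C25 pentaenoate (ester reduction, desilylation) ⇐ dehydration of the adduct from the key union: a vinylogous Mukaiyama aldol between a C20 furanoid polyenal and the silyl dienolate of ethyl tiglate, forming the central C15–C15′ bond.
2. C20 polyenal ⇐ C15 furanoid enal by Horner–Wadsworth–Emmons C5 extension, reduction and allylic oxidation.
3. Dihydrofuran ring (formed last) ⇐ gold-catalysed cyclisation of an α-hydroxy vinylallene ⇐ anti-SN2′ hydride opening of a propargylic epoxide ⇐ Sonogashira coupling of an epoxy alkyne with an (E)-enol triflate.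
4. Epoxide ring (formed first, later opened) ⇐ Sharpless epoxidation of the allylic alcohol made from (4R,6R)-actinol; the cyclohexane ring and C3 are bought with actinol.

Assumption: (4R,6R)-actinol, the commercial zeaxanthin building block, is purchased.

Notation: atom labels follow carotenoid numbering (C1 gem-dimethyl carbon, C3 carbinol, C5 and C8 the ether carbons, then C9–C15 and C15′–C12′ along the chain). TBS = tert-butyldimethylsilyl, TES = triethylsilyl. Fur = (2R,6S,7aR)-6-(TBS-oxy)-4,4,7a-trimethyl-2,4,5,6,7,7a-hexahydro-1-benzofuran-2-yl. IPr = 1,3-bis(2,6-diisopropylphenyl)imidazol-2-ylidene.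

## Route

Step 1
Reactants: 1 (4R,6R)-4-hydroxy-2,2,6-trimethylcyclohexan-1-one ((4R,6R)-actinol)
Product: 2 (4R,6R)-4-(TBS-oxy)-2,2,6-trimethylcyclohexan-1-one
Conditions: TBSCl, imidazole, DMF, rt
Reagents that add atoms: tert-butyldimethylsilyl chloride (TBSCl), CC(C)(C)[Si](C)(C)Cl
Why: Standard O-silylation of the secondary alcohol protects C3–OH for the whole route without touching a stereocentre.

Step 2
Reactants: 2 (4R,6R)-4-(TBS-oxy)-2,2,6-trimethylcyclohexan-1-one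
Product: 4 (4R)-4-(TBS-oxy)-2,6,6-trimethylcyclohex-1-en-1-yl trifluoromethanesulfonate, via lithium enolate 3 (not isolated)
Conditions: LiN(i-Pr)2, THF, −78 °C to 0 °C; then PhNTf2, 0 °C to rt
Reagents that add atoms: N-phenylbis(trifluoromethanesulfonimide) (PhNTf2), O=S(=O)(N(c1ccccc1)S(=O)(=O)C(F)(F)F)C(F)(F)F
Why: Enolate O-triflation is regiochemically unambiguous because only one α-carbon carries a hydrogen; the methyl-bearing α-centre of actinol is deliberately erased.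

Step 3
Reactants: 4 (4R)-4-(TBS-oxy)-2,6,6-trimethylcyclohex-1-en-1-yl trifluoromethanesulfonate
Product: 5 methyl (4R)-4-(TBS-oxy)-2,6,6-trimethylcyclohex-1-ene-1-carboxylate
Conditions: Pd(OAc)2 (5 mol%), PPh3, CO (1 atm), MeOH, Et3N, DMF, 70 °C
Reagents that add atoms: carbon monoxide, [C-]#[O+]; methanol, CO
Why: Palladium-catalysed alkoxycarbonylation of the enol triflate (oxidative addition, CO insertion, methanolysis) installs C7.

Step 4
Reactants: 5 methyl (4R)-4-(TBS-oxy)-2,6,6-trimethylcyclohex-1-ene-1-carboxylate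
Product: 6 [(4R)-4-(TBS-oxy)-2,6,6-trimethylcyclohex-1-en-1-yl]methanol
Conditions: i-Bu2AlH (2.5 equiv), CH2Cl2, −78 °C to 0 °C; aq. KNaC4H4O6
Reagents that add atoms: none
Why: 1,2-Reduction of the conjugated ester gives the primary allylic alcohol needed to direct the epoxidation.

Step 5
Reactants: 6 [(4R)-4-(TBS-oxy)-2,6,6-trimethylcyclohex-1-en-1-yl]methanol
Product: 7 [(1R,4S,6R)-4-(TBS-oxy)-2,2,6-trimethyl-7-oxabicyclo[4.1.0]heptan-1-yl]methanol (epoxide anti to OTBS)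
Conditions: Ti(OiPr)4, D-(−)-diethyl tartrate, t-BuOOH, 4 Å MS, CH2Cl2, −20 °C
Reagents that add atoms: tert-butyl hydroperoxide, CC(C)(C)OO
Why: Sharpless asymmetric epoxidation; the D-(−)-tartrate titanium complex delivers oxygen under reagent control to the face anti to the C3 silyloxy group, setting C5 (R) and the temporary C6 centre.

Step 6
Reactants: 7 [(1R,4S,6R)-4-(TBS-oxy)-2,2,6-trimethyl-7-oxabicyclo[4.1.0]heptan-1-yl]methanol
Product: 8 (1S,4S,6R)-4-(TBS-oxy)-2,2,6-trimethyl-7-oxabicyclo[4.1.0]heptane-1-carbaldehyde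
Conditions: Pr4N[RuO4] (5 mol%), N-methylmorpholine N-oxide, 4 Å MS, CH2Cl2, rt
Reagents that add atoms: none
Why: Ley–Griffith oxidation under neutral conditions gives an aldehyde with no α-hydrogen, so nothing can epimerise and the epoxide survives.

Step 7
Reactants: 8 (1S,4S,6R)-4-(TBS-oxy)-2,2,6-trimethyl-7-oxabicyclo[4.1.0]heptane-1-carbaldehyde
Product: 9 tert-butyl{[(1R,3S,6R)-6-ethynyl-1,5,5-trimethyl-7-oxabicyclo[4.1.0]heptan-3-yl]oxy}dimethylsilane
Conditions: dimethyl (1-diazo-2-oxopropyl)phosphonate, K2CO3, MeOH, 0 °C to rt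
Reagents that add atoms: Ohira–Bestmann reagent (dimethyl (1-diazo-2-oxopropyl)phosphonate), COP(=O)(OC)C(=[N+]=[N-])C(C)=O
Why: Seyferth–Gilbert homologation in the Ohira–Bestmann variant converts the non-enolisable aldehyde into the terminal alkyne (C8) under mild base that leaves the epoxide intact.

Step 8
Reactants: 10 ethyl 3-oxobutanoate (ethyl acetoacetate)
Product: 11 ethyl (2E)-3-(trifluoromethanesulfonyloxy)but-2-enoate
Conditions: Tf2O, aq. Me4NOH, hexanes, 5 °C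
Reagents that add atoms: trifluoromethanesulfonic anhydride (Tf2O), O=S(=O)(OS(=O)(=O)C(F)(F)F)C(F)(F)F
Why: Stereoselective enolate O-sulfonylation; the non-chelated tetramethylammonium enolate reacts in its extended form and gives the (E)-enol triflate (triflate trans to the ester).

Step 9
Reactants: 11 ethyl (2E)-3-(trifluoromethanesulfonyloxy)but-2-enoate
Product: 12 (2E)-4-hydroxybut-2-en-2-yl trifluoromethanesulfonate
Conditions: i-Bu2AlH (2.2 equiv), CH2Cl2, −78 °C; aq. KNaC4H4O6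
Reagents that add atoms: none
Why: 1,2-Reduction of the ester at low temperature leaves the vinyl triflate and its geometry untouched.

Step 10
Reactants: 12 (2E)-4-hydroxybut-2-en-2-yl trifluoromethanesulfonate
Product: 13 (2E)-4-(triethylsilyloxy)but-2-en-2-yl trifluoromethanesulfonate
Conditions: TESCl, imidazole, CH2Cl2, 0 °C
Reagents that add atoms: chlorotriethylsilane (TESCl), CC[Si](Cl)(CC)CC
Why: O-Silylation gives a C11 protecting group that is inert to copper hydride and can later be removed selectively beside the secondary TBS ether.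

Step 11
Reactants: 9 tert-butyl{[(1R,3S,6R)-6-ethynyl-1,5,5-trimethyl-7-oxabicyclo[4.1.0]heptan-3-yl]oxy}dimethylsilane, 13 (2E)-4-(triethylsilyloxy)but-2-en-2-yl trifluoromethanesulfonate
Product: 14 tert-butyldimethyl{[(1R,3S,6R)-1,5,5-trimethyl-6-[(3E)-3-methyl-5-(triethylsilyloxy)pent-3-en-1-yn-1-yl]-7-oxabicyclo[4.1.0]heptan-3-yl]oxy}silane
Conditions: Pd(PPh3)4 (5 mol%), CuI (10 mol%), i-Pr2NH, THF, rt
Reagents that add atoms: none
Why: Sonogashira coupling forms the C8–C9 bond with retention of the enol triflate geometry, fixing the 9E alkene.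

Step 12
Reactants: 14 tert-butyldimethyl{[(1R,3S,6R)-1,5,5-trimethyl-6-[(3E)-3-methyl-5-(triethylsilyloxy)pent-3-en-1-yn-1-yl]-7-oxabicyclo[4.1.0]heptan-3-yl]oxy}silane
Product: 15 (1R,5S)-5-(TBS-oxy)-1,3,3-trimethyl-2-[(3E)-3-methyl-5-(triethylsilyloxy)penta-1,3-dien-1-ylidene]cyclohexan-1-ol (allene axis S; C9 substituent on the side of the C5 hydroxyl)
Conditions: (IPr)CuCl (5 mol%), NaOt-Bu (10 mol%), (EtO)2MeSiH, t-BuOH, toluene, 0 °C
Reagents that add atoms: none
Why: Copper hydride-catalysed SN2′ reduction of a propargylic epoxide; syn-hydrocupration then anti β-alkoxide elimination puts hydride on C8 anti to the departing C6–O bond, so the epoxide configuration becomes the S allene axis while C5 keeps its oxygen with retention.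

Step 13
Reactants: 15 (1R,5S)-5-(TBS-oxy)-1,3,3-trimethyl-2-[(3E)-3-methyl-5-(triethylsilyloxy)penta-1,3-dien-1-ylidene]cyclohexan-1-ol
Product: 16 triethyl{[(2E)-3-Fur-but-2-en-1-yl]oxy}silane
Conditions: AuCl3 (2 mol%), THF, 0 °C to rt, dark
Reagents that add atoms: none
Why: Gold-catalysed 5-endo cycloisomerisation of an α-hydroxyallene to a 2,5-dihydrofuran; the C5 oxygen adds to C8 in the ring plane with complete axis-to-centre chirality transfer, so the S allene gives 8R (side chain trans to the C5 methyl).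

Step 14
Reactants: 16 triethyl{[(2E)-3-Fur-but-2-en-1-yl]oxy}silane
Product: 17 (2E)-3-Fur-but-2-en-1-ol
Conditions: HF·pyridine, pyridine, THF, 0 °C
Reagents that add atoms: none
Why: Buffered fluoride desilylation removes the primary TES ether much faster than the secondary TBS ether and is too weakly acidic to ionise the doubly allylic C8–O bond.

Step 15
Reactants: 17 (2E)-3-Fur-but-2-en-1-ol
Product: 18 (2E)-3-Fur-but-2-enal
Conditions: MnO2 (activated, 20 equiv), CH2Cl2, rt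
Reagents that add atoms: none
Why: Chemoselective allylic oxidation gives the enal under neutral conditions that cannot epimerise C8.

Step 16
Reactants: 18 (2E)-3-Fur-but-2-enal, 19 ethyl (2E)-4-(diethoxyphosphoryl)-3-methylbut-2-enoate
Product: 21 ethyl (2E,4E,6E)-7-Fur-3-methylocta-2,4,6-trienoate, via lithio phosphonate 20 (not isolated)
Conditions: LiN(SiMe3)2, THF–DMPU, −78 °C; then 18, −78 °C to 0 °C
Reagents that add atoms: none
Why: Horner–Wadsworth–Emmons olefination with the stabilised allylic phosphonate anion gives the 11E alkene and mainly the 13E enoate (minor 13Z isomer removed by chromatography) without enolising towards C8.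

Step 17
Reactants: 21 ethyl (2E,4E,6E)-7-Fur-3-methylocta-2,4,6-trienoate
Product: 22 (2E,4E,6E)-7-Fur-3-methylocta-2,4,6-trien-1-ol
Conditions: i-Bu2AlH (2.2 equiv), CH2Cl2, −78 °C; aq. KNaC4H4O6
Reagents that add atoms: none
Why: 1,2-Reduction of the trienoate gives the allylic alcohol with a neutral work-up.

Step 18
Reactants: 22 (2E,4E,6E)-7-Fur-3-methylocta-2,4,6-trien-1-ol
Product: 23 (2E,4E,6E)-7-Fur-3-methylocta-2,4,6-trienal
Conditions: MnO2, CH2Cl2, rt, dark
Reagents that add atoms: none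
Why: Allylic oxidation, as in retinol-to-retinal chemistry, gives the C20 polyenal (C15 aldehyde) without acid or base.

Step 19
Reactants: 24 ethyl (2E)-2-methylbut-2-enoate (ethyl tiglate)
Product: 26 [(1-ethoxy-2-methylbuta-1,3-dien-1-yl)oxy]trimethylsilane, via lithium dienolate 25 (not isolated)
Conditions: LiN(i-Pr)2, THF–DMPU, −78 °C; then TMSCl, −78 °C to rt
Reagents that add atoms: chlorotrimethylsilane (TMSCl), C[Si](C)(C)Cl
Why: γ-Deprotonation of the enoate and O-silylation of the dienolate give the silyl ketene acetal used as the vinylogous aldol donor.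

Step 20
Reactants: 23 (2E,4E,6E)-7-Fur-3-methylocta-2,4,6-trienal, 26 [(1-ethoxy-2-methylbuta-1,3-dien-1-yl)oxy]trimethylsilane
Product: 27 ethyl (2E,6E,8E,10E)-11-Fur-5-hydroxy-2,7-dimethyldodeca-2,6,8,10-tetraenoate (epimer mixture at the carbinol carbon C15)
Conditions: BF3·OEt2 (1.1 equiv), CH2Cl2–Et2O, −78 °C; Et3N then aq. NaHCO3 at −78 °C
Reagents that add atoms: none
Why: Vinylogous Mukaiyama aldol addition; the BF3-activated aldehyde is attacked through an open transition state by the unhindered γ-carbon (the α-carbon is blocked by its methyl), forming the C15–C15′ bond and the (E)-α-methyl enoate, while the new carbinol centre is an epimer mixture that is removed in the next step.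

Step 21
Reactants: 27 ethyl (2E,6E,8E,10E)-11-Fur-5-hydroxy-2,7-dimethyldodeca-2,6,8,10-tetraenoate
Product: 29 ethyl (2E,4E,6E,8E,10E)-11-Fur-2,7-dimethyldodeca-2,4,6,8,10-pentaenoate, via acetate 28 (not isolated)
Conditions: Ac2O, Et3N, DMAP (cat.), CH2Cl2, 0 °C; then DBU, 0 °C to rt
Reagents that add atoms: none
Why: Acetylation followed by vinylogous E1cB elimination through the ester dienolate gives the fully conjugated pentaenoate with the thermodynamically favoured 15E bond and erases the temporary carbinol centre.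

Step 22
Reactants: 29 ethyl (2E,4E,6E,8E,10E)-11-Fur-2,7-dimethyldodeca-2,4,6,8,10-pentaenoate
Product: 30 (2E,4E,6E,8E,10E)-11-Fur-2,7-dimethyldodeca-2,4,6,8,10-pentaen-1-ol
Conditions: i-Bu2AlH (2.2 equiv), CH2Cl2, −78 °C; aq. KNaC4H4O6
Reagents that add atoms: none
Why: 1,2-Reduction of the conjugated ester gives the C12′ allylic alcohol with a neutral work-up.

Step 23
Reactants: 30 (2E,4E,6E,8E,10E)-11-Fur-2,7-dimethyldodeca-2,4,6,8,10-pentaen-1-ol
Product: 31 (2R,6S,7aR)-2-[(2E,4E,6E,8E,10E)-12-hydroxy-6,11-dimethyldodeca-2,4,6,8,10-pentaen-2-yl]-4,4,7a-trimethyl-2,4,5,6,7,7a-hexahydro-1-benzofuran-6-ol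
Conditions: Bu4NF, THF, 0 °C to rt, dark
Reagents that add atoms: none
Why: Fluoride desilylation frees the C3 hydroxyl under non-acidic conditions that spare the polyene, the allylic alcohol and the C8 centre.

## Compound list

1 | (4R,6R)-4-hydroxy-2,2,6-trimethylcyclohexan-1-one ((4R,6R)-actinol) | O=C1C(C)(C)C[C@H](O)C[C@H]1C | starting material
2 | (4R,6R)-4-(TBS-oxy)-2,2,6-trimethylcyclohexan-1-one | O=C1C(C)(C)C[C@H](O[Si](C)(C)C(C)(C)C)C[C@H]1C | intermediate
3 | lithium (4R)-4-(TBS-oxy)-2,6,6-trimethylcyclohex-1-en-1-olate (lithium enolate) | [Li+].CC1=C([O-])C(C)(C)C[C@H](O[Si](C)(C)C(C)(C)C)C1 | intermediate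
4 | (4R)-4-(TBS-oxy)-2,6,6-trimethylcyclohex-1-en-1-yl trifluoromethanesulfonate | CC1=C(OS(=O)(=O)C(F)(F)F)C(C)(C)C[C@H](O[Si](C)(C)C(C)(C)C)C1 | intermediate
5 | methyl (4R)-4-(TBS-oxy)-2,6,6-trimethylcyclohex-1-ene-1-carboxylate | CC1=C(C(=O)OC)C(C)(C)C[C@H](O[Si](C)(C)C(C)(C)C)C1 | intermediate
6 | [(4R)-4-(TBS-oxy)-2,6,6-trimethylcyclohex-1-en-1-yl]methanol | CC1=C(CO)C(C)(C)C[C@H](O[Si](C)(C)C(C)(C)C)C1 | intermediate
7 | [(1R,4S,6R)-4-(TBS-oxy)-2,2,6-trimethyl-7-oxabicyclo[4.1.0]heptan-1-yl]methanol (epoxide anti to OTBS) | OC[C@@]12O[C@]1(C)C[C@@H](O[Si](C)(C)C(C)(C)C)CC2(C)C | intermediate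
8 | (1S,4S,6R)-4-(TBS-oxy)-2,2,6-trimethyl-7-oxabicyclo[4.1.0]heptane-1-carbaldehyde | O=C[C@@]12O[C@]1(C)C[C@@H](O[Si](C)(C)C(C)(C)C)CC2(C)C | intermediate
9 | tert-butyl{[(1R,3S,6R)-6-ethynyl-1,5,5-trimethyl-7-oxabicyclo[4.1.0]heptan-3-yl]oxy}dimethylsilane | C#C[C@@]12O[C@]1(C)C[C@@H](O[Si](C)(C)C(C)(C)C)CC2(C)C | intermediate
10 | ethyl 3-oxobutanoate (ethyl acetoacetate) | CCOC(=O)CC(C)=O | starting material
11 | ethyl (2E)-3-(trifluoromethanesulfonyloxy)but-2-enoate | CCOC(=O)/C=C(\C)OS(=O)(=O)C(F)(F)F | intermediate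
12 | (2E)-4-hydroxybut-2-en-2-yl trifluoromethanesulfonate | OC/C=C(\C)OS(=O)(=O)C(F)(F)F | intermediate
13 | (2E)-4-(triethylsilyloxy)but-2-en-2-yl trifluoromethanesulfonate | CC[Si](CC)(CC)OC/C=C(\C)OS(=O)(=O)C(F)(F)F | intermediate
14 | tert-butyldimethyl{[(1R,3S,6R)-1,5,5-trimethyl-6-[(3E)-3-methyl-5-(triethylsilyloxy)pent-3-en-1-yn-1-yl]-7-oxabicyclo[4.1.0]heptan-3-yl]oxy}silane | CC[Si](CC)(CC)OC/C=C(\C)C#C[C@@]12O[C@]1(C)C[C@@H](O[Si](C)(C)C(C)(C)C)CC2(C)C | intermediate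
15 | (1R,5S)-5-(TBS-oxy)-1,3,3-trimethyl-2-[(3E)-3-methyl-5-(triethylsilyloxy)penta-1,3-dien-1-ylidene]cyclohexan-1-ol (allene axis S; C9 substituent on the side of the C5 hydroxyl) | CC[Si](CC)(CC)OC/C=C(\C)C=[C@]=C1C(C)(C)C[C@H](O[Si](C)(C)C(C)(C)C)C[C@@]1(C)O | intermediate
16 | triethyl{[(2E)-3-Fur-but-2-en-1-yl]oxy}silane | CC[Si](CC)(CC)OC/C=C(\C)[C@H]1C=C2C(C)(C)C[C@H](O[Si](C)(C)C(C)(C)C)C[C@@]2(C)O1 | intermediate
17 | (2E)-3-Fur-but-2-en-1-ol | OC/C=C(\C)[C@H]1C=C2C(C)(C)C[C@H](O[Si](C)(C)C(C)(C)C)C[C@@]2(C)O1 | intermediate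
18 | (2E)-3-Fur-but-2-enal | O=C/C=C(\C)[C@H]1C=C2C(C)(C)C[C@H](O[Si](C)(C)C(C)(C)C)C[C@@]2(C)O1 | intermediate
19 | ethyl (2E)-4-(diethoxyphosphoryl)-3-methylbut-2-enoate (commercial, mainly E) | CCOC(=O)/C=C(\C)CP(=O)(OCC)OCC | starting material
20 | lithium salt of the C4 carbanion of 19 (lithio phosphonate) | [Li+].CCOC(=O)C=C(C)[CH-]P(=O)(OCC)OCC | intermediate
21 | ethyl (2E,4E,6E)-7-Fur-3-methylocta-2,4,6-trienoate | CCOC(=O)/C=C(C)/C=C/C=C(\C)[C@H]1C=C2C(C)(C)C[C@H](O[Si](C)(C)C(C)(C)C)C[C@@]2(C)O1 | intermediate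
22 | (2E,4E,6E)-7-Fur-3-methylocta-2,4,6-trien-1-ol | OC/C=C(C)/C=C/C=C(\C)[C@H]1C=C2C(C)(C)C[C@H](O[Si](C)(C)C(C)(C)C)C[C@@]2(C)O1 | intermediate
23 | (2E,4E,6E)-7-Fur-3-methylocta-2,4,6-trienal | O=C/C=C(C)/C=C/C=C(\C)[C@H]1C=C2C(C)(C)C[C@H](O[Si](C)(C)C(C)(C)C)C[C@@]2(C)O1 | intermediate
24 | ethyl (2E)-2-methylbut-2-enoate (ethyl tiglate) | C/C=C(\C)C(=O)OCC | starting material
25 | lithium 1-ethoxy-2-methylbuta-1,3-dien-1-olate (lithium dienolate) | [Li+].C=CC(C)=C([O-])OCC | intermediate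
26 | [(1-ethoxy-2-methylbuta-1,3-dien-1-yl)oxy]trimethylsilane (ketene acetal E/Z mixture) | C=CC(C)=C(OCC)O[Si](C)(C)C | intermediate
27 | ethyl (2E,6E,8E,10E)-11-Fur-5-hydroxy-2,7-dimethyldodeca-2,6,8,10-tetraenoate (carbinol epimers) | CCOC(=O)/C(C)=C/CC(O)/C=C(C)/C=C/C=C(\C)[C@H]1C=C2C(C)(C)C[C@H](O[Si](C)(C)C(C)(C)C)C[C@@]2(C)O1 | intermediate
28 | ethyl (2E,6E,8E,10E)-5-acetoxy-11-Fur-2,7-dimethyldodeca-2,6,8,10-tetraenoate | CCOC(=O)/C(C)=C/CC(OC(C)=O)/C=C(C)/C=C/C=C(\C)[C@H]1C=C2C(C)(C)C[C@H](O[Si](C)(C)C(C)(C)C)C[C@@]2(C)O1 | intermediate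
29 | ethyl (2E,4E,6E,8E,10E)-11-Fur-2,7-dimethyldodeca-2,4,6,8,10-pentaenoate | CCOC(=O)/C(C)=C/C=C/C=C(C)/C=C/C=C(\C)[C@H]1C=C2C(C)(C)C[C@H](O[Si](C)(C)C(C)(C)C)C[C@@]2(C)O1 | intermediate
30 | (2E,4E,6E,8E,10E)-11-Fur-2,7-dimethyldodeca-2,4,6,8,10-pentaen-1-ol | OC/C(C)=C/C=C/C=C(C)/C=C/C=C(\C)[C@H]1C=C2C(C)(C)C[C@H](O[Si](C)(C)C(C)(C)C)C[C@@]2(C)O1 | intermediate
31 | (2R,6S,7aR)-2-[(2E,4E,6E,8E,10E)-12-hydroxy-6,11-dimethyldodeca-2,4,6,8,10-pentaen-2-yl]-4,4,7a-trimethyl-2,4,5,6,7,7a-hexahydro-1-benzofuran-6-ol ((3S,5R,8R)-5,8-epoxy-5,8-dihydro-12′-apo-β-carotene-3,12′-diol) | CC(/C=C/C=C(\C)[C@H]1C=C2C(C)(C)C[C@H](O)C[C@@]2(C)O1)=C\C=C\C=C(/C)CO | target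

## Step count and risks

Total: 23 steps. Longest linear sequence: 19 steps (steps 1–7, 11–18 and 20–23); steps 8–10 and 19 are side branches.

The three steps most likely to fail:

- **Step 12, copper hydride SN2′ reduction.** The alkyne is vinyl-substituted and sits next to two fully substituted carbons, so hydrocupration could take the wrong regiochemistry or over-reduce. The fallback sets out from 8 and comes back to the route at 17, at the cost of stereocontrol at C8. Olefination of 8 with lithio phosphonate 20 gives the epoxy dienoate ethyl (2E,4E)-5-[(1S,4S,6R)-4-(TBS-oxy)-2,2,6-trimethyl-7-oxabicyclo[4.1.0]heptan-1-yl]-3-methylpenta-2,4-dienoate F1. Reduction with i-Bu2AlH gives the epoxy dienol (2E,4E)-5-[(1S,4S,6R)-4-(TBS-oxy)-2,2,6-trimethyl-7-oxabicyclo[4.1.0]heptan-1-yl]-3-methylpenta-2,4-dien-1-ol F2. Acid-catalysed epoxide-to-furanoid rearrangement (trace HCl, CHCl3, 0 °C) then gives 17 together with its C8 epimer (2E)-3-[(2S,6S,7aR)-6-(TBS-oxy)-4,4,7a-trimethyl-2,4,5,6,7,7a-hexahydro-1-benzofuran-2-yl]but-2-en-1-ol F3, which is removed by chromatography. C5 is retained in this rearrangement, but C8 forms as a mixture.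

- **Step 13, gold-catalysed cyclisation.** The vinylallene could undergo gold-induced carbocyclisation, or the Lewis acid could ionise the doubly allylic C8–O bond of the product. The fallback sets out from 15 and comes back at 16. Iodocyclisation with N-iodosuccinimide (CH2Cl2, 0 °C) follows the same axis-to-centre course and gives the vinyl iodide tert-butyl{[(2S,6S,7aR)-3-iodo-4,4,7a-trimethyl-2-[(2E)-4-(triethylsilyloxy)but-2-en-2-yl]-2,4,5,6,7,7a-hexahydro-1-benzofuran-6-yl]oxy}dimethylsilane F4 (same spatial arrangement as 16; the descriptor at the ring carbon changes only because iodine raises a priority). Hydrogenolysis of the vinyl iodide with Pd(PPh3)4, HCO2H and Et3N in DMF then gives 16.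

- **Step 20, vinylogous Mukaiyama aldol.** The Lewis acid meets an acid-sensitive tetraenal, and the allylic aldol adduct can ionise. The fallback sets out from 23 and comes back at 29, keeping an aldol as the bond-forming event. Two-carbon homologation of 23 with (triphenylphosphoranylidene)acetaldehyde (toluene, 80 °C) gives the pentaenal (2E,4E,6E,8E)-9-Fur-5-methyldeca-2,4,6,8-tetraenal F5. Aldol addition of the lithium enolate of ethyl propionate (LiN(i-Pr)2, THF, −78 °C) gives the β-hydroxy ester ethyl (4E,6E,8E,10E)-11-Fur-3-hydroxy-2,7-dimethyldodeca-4,6,8,10-tetraenoate F6 as a diastereomer mixture. Acetylation (Ac2O, Et3N, DMAP) gives the acetate ethyl (4E,6E,8E,10E)-3-acetoxy-11-Fur-2,7-dimethyldodeca-4,6,8,10-tetraenoate F7, and DBU elimination in the same flask gives 29.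

Further compounds
F1 | step 12 | ethyl (2E,4E)-5-[(1S,4S,6R)-4-(TBS-oxy)-2,2,6-trimethyl-7-oxabicyclo[4.1.0]heptan-1-yl]-3-methylpenta-2,4-dienoate | CCOC(=O)/C=C(C)/C=C/[C@@]12O[C@]1(C)C[C@@H](O[Si](C)(C)C(C)(C)C)CC2(C)C
F2 | step 12 | (2E,4E)-5-[(1S,4S,6R)-4-(TBS-oxy)-2,2,6-trimethyl-7-oxabicyclo[4.1.0]heptan-1-yl]-3-methylpenta-2,4-dien-1-ol | OC/C=C(C)/C=C/[C@@]12O[C@]1(C)C[C@@H](O[Si](C)(C)C(C)(C)C)CC2(C)C
F3 | step 12 | (2E)-3-[(2S,6S,7aR)-6-(TBS-oxy)-4,4,7a-trimethyl-2,4,5,6,7,7a-hexahydro-1-benzofuran-2-yl]but-2-en-1-ol (C8 epimer of 17) | OC/C=C(\C)[C@@H]1C=C2C(C)(C)C[C@H](O[Si](C)(C)C(C)(C)C)C[C@@]2(C)O1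
F4 | step 13 | tert-butyl{[(2S,6S,7aR)-3-iodo-4,4,7a-trimethyl-2-[(2E)-4-(triethylsilyloxy)but-2-en-2-yl]-2,4,5,6,7,7a-hexahydro-1-benzofuran-6-yl]oxy}dimethylsilane | CC[Si](CC)(CC)OC/C=C(\C)[C@H]1C(I)=C2C(C)(C)C[C@H](O[Si](C)(C)C(C)(C)C)C[C@@]2(C)O1
F5 | step 20 | (2E,4E,6E,8E)-9-Fur-5-methyldeca-2,4,6,8-tetraenal | O=C/C=C/C=C(C)/C=C/C=C(\C)[C@H]1C=C2C(C)(C)C[C@H](O[Si](C)(C)C(C)(C)C)C[C@@]2(C)O1
F6 | step 20 | ethyl (4E,6E,8E,10E)-11-Fur-3-hydroxy-2,7-dimethyldodeca-4,6,8,10-tetraenoate (diastereomer mixture) | CCOC(=O)C(C)C(O)/C=C/C=C(C)/C=C/C=C(\C)[C@H]1C=C2C(C)(C)C[C@H](O[Si](C)(C)C(C)(C)C)C[C@@]2(C)O1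
F7 | step 20 | ethyl (4E,6E,8E,10E)-3-acetoxy-11-Fur-2,7-dimethyldodeca-4,6,8,10-tetraenoate | CCOC(=O)C(C)C(OC(C)=O)/C=C/C=C(C)/C=C/C=C(\C)[C@H]1C=C2C(C)(C)C[C@H](O[Si](C)(C)C(C)(C)C)C[C@@]2(C)O1
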